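**Retrosynthetic overview**
- The flavone C-ring is the only ring formed, and it is formed last, by iodine/DMSO oxidative cyclisation of a 2'-hydroxychalcone.
- The chalcone Cα–Cβ bond (C3–C2 of the flavone) comes from an intermolecular Claisen–Schmidt aldol condensation of 6'-hydroxy-2',3'-dimethoxyacetophenone with 3,4,5-trimethoxybenzaldehyde.
- The acetophenone comes from MOM-protected 3,4-dimethoxyphenol by directed ortho-lithiation between OMOM and OMe, acetaldehyde trapping, oxidation and MOM removal.
- Both benzene rings are bought intact.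

Assumption: the target (5,6,3',4',5'-pentamethoxyflavone) has no stereocentre, so no enantiocontrol is needed; the stereocentres in 7, 11, 13 and 14 are racemic and are all destroyed before the target.

**Route**

Step 1
Reactants: 1 3,4-dimethoxyphenol; 2 chloromethyl methyl ether (MOMCl)
Product: 4 1,2-dimethoxy-4-(methoxymethoxy)benzene, via sodium 3,4-dimethoxyphenoxide 3 (not isolated)
Conditions: NaH (1.2 equiv), DMF, 0 °C; then MOMCl (1.2 equiv), 0 °C → rt
Reagents that add atoms: chloromethyl methyl ether, COCCl
Why: Williamson-type O-alkylation of the phenoxide by the highly reactive α-chloro ether gives the MOM ether, which is base-stable and a strong ortho-directing group.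

Step 2
Reactants: 4 1,2-dimethoxy-4-(methoxymethoxy)benzene; 5 acetaldehyde
Product: 7 rac-1-[2,3-dimethoxy-6-(methoxymethoxy)phenyl]ethan-1-ol, via aryllithium 6 (not isolated)
Conditions: n-BuLi (1.2 equiv), TMEDA, THF, 0 °C, 1 h; then MeCHO (3 equiv), −78 °C → rt; H2O quench
Reagents that add atoms: acetaldehyde, CC=O
Why: Directed ortho-metalation occurs at the C–H flanked by OMOM and OMe (cooperative 1,3-direction), and 1,2-addition of the aryllithium to acetaldehyde gives the racemic carbinol, whose stereocentre is removed in step 3.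

Step 3
Reactants: 7 rac-1-[2,3-dimethoxy-6-(methoxymethoxy)phenyl]ethan-1-ol
Product: 8 1-[2,3-dimethoxy-6-(methoxymethoxy)phenyl]ethan-1-one
Conditions: Dess–Martin periodinane (1.3 equiv), NaHCO3, CH2Cl2, 0 °C → rt
Reagents that add atoms: none
Why: Dess–Martin oxidation of the hindered benzylic secondary alcohol is mild and, with bicarbonate buffering, leaves the acid-labile MOM ether and the electron-rich ring untouched.

Step 4
Reactants: 8 1-[2,3-dimethoxy-6-(methoxymethoxy)phenyl]ethan-1-one
Product: 9 1-(6-hydroxy-2,3-dimethoxyphenyl)ethan-1-one (6'-hydroxy-2',3'-dimethoxyacetophenone)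
Conditions: conc. HCl (cat.), MeOH, 50 °C
Reagents that add atoms: none
Why: Acid-catalysed acetal exchange (MOM cleavage) frees the phenol, which is stabilised by hydrogen bonding to the ortho carbonyl, while aryl methyl ethers are inert to dilute HCl.

Step 5
Reactants: 9 1-(6-hydroxy-2,3-dimethoxyphenyl)ethan-1-one; 10 3,4,5-trimethoxybenzaldehyde
Product: 12 (E)-1-(6-hydroxy-2,3-dimethoxyphenyl)-3-(3,4,5-trimethoxyphenyl)prop-2-en-1-one, via aldol adduct 11 (not isolated)
Conditions: KOH (50% aq, excess), EtOH, rt, 24–48 h; then dil. HCl to pH 3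
Reagents that add atoms: 3,4,5-trimethoxybenzaldehyde, COc1cc(C=O)cc(OC)c1OC
Why: In this Claisen–Schmidt (crossed aldol) condensation the methyl ketone enolate adds to the non-enolisable aldehyde and E1cB dehydration gives the thermodynamically favoured E-enone; any material that ring-closes to the flavanone is converted to the same product in step 6.

Step 6
Reactants: 12 (E)-1-(6-hydroxy-2,3-dimethoxyphenyl)-3-(3,4,5-trimethoxyphenyl)prop-2-en-1-one
Product: 15 5,6-dimethoxy-2-(3,4,5-trimethoxyphenyl)-4H-chromen-4-one (Cerosilin B), via flavanone 13 (not isolated), via 3-iodoflavanone 14 (not isolated)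
Conditions: I2 (10 mol%), DMSO, 130 °C, 2–3 h; aq. Na2S2O3 work-up
Reagents that add atoms: none
Why: In this iodine/DMSO oxidative cyclisation, intramolecular oxa-Michael addition of the phenol is followed by α-iodination and loss of HI to give the aromatic 4-pyranone, and DMSO reoxidises HI to I2 so iodine stays catalytic.

**Compound list**
1 | 3,4-dimethoxyphenol | COc1ccc(O)cc1OC | starting material
2 | chloromethyl methyl ether (MOMCl) | COCCl | starting material
3 | sodium 3,4-dimethoxyphenoxide | COc1ccc([O-])cc1OC.[Na+] | intermediate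
4 | 1,2-dimethoxy-4-(methoxymethoxy)benzene | COCOc1ccc(OC)c(OC)c1 | intermediate
5 | acetaldehyde | CC=O | starting material
6 | [2,3-dimethoxy-6-(methoxymethoxy)phenyl]lithium | [Li]c1c(OCOC)ccc(OC)c1OC | intermediate
7 | rac-1-[2,3-dimethoxy-6-(methoxymethoxy)phenyl]ethan-1-ol (racemic) | CC(O)c1c(OCOC)ccc(OC)c1OC | intermediate
8 | 1-[2,3-dimethoxy-6-(methoxymethoxy)phenyl]ethan-1-one | CC(=O)c1c(OCOC)ccc(OC)c1OC | intermediate
9 | 1-(6-hydroxy-2,3-dimethoxyphenyl)ethan-1-one | CC(=O)c1c(O)ccc(OC)c1OC | intermediate
10 | 3,4,5-trimethoxybenzaldehyde | COc1cc(C=O)cc(OC)c1OC | starting material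
11 | rac-3-hydroxy-1-(6-hydroxy-2,3-dimethoxyphenyl)-3-(3,4,5-trimethoxyphenyl)propan-1-one (racemic aldol adduct) | COc1cc(C(O)CC(=O)c2c(O)ccc(OC)c2OC)cc(OC)c1OC | intermediate
12 | (E)-1-(6-hydroxy-2,3-dimethoxyphenyl)-3-(3,4,5-trimethoxyphenyl)prop-2-en-1-one | COc1cc(/C=C/C(=O)c2c(O)ccc(OC)c2OC)cc(OC)c1OC | intermediate
13 | rac-5,6-dimethoxy-2-(3,4,5-trimethoxyphenyl)chroman-4-one (racemic flavanone) | COc1cc(C2CC(=O)c3c(OC)c(OC)ccc3O2)cc(OC)c1OC | intermediate
14 | 3-iodo-5,6-dimethoxy-2-(3,4,5-trimethoxyphenyl)chroman-4-one (racemic, relative configuration of no consequence) | COc1cc(C2Oc3ccc(OC)c(OC)c3C(=O)C2I)cc(OC)c1OC | intermediate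
15 | 5,6-dimethoxy-2-(3,4,5-trimethoxyphenyl)-4H-chromen-4-one (Cerosilin B; achiral) | COc1cc(-c2cc(=O)c3c(OC)c(OC)ccc3o2)cc(OC)c1OC | target

**Totals**
Total step count: 6. Longest linear sequence: 6 steps (from 3,4-dimethoxyphenol 1).

**Three steps most likely to fail, with fallbacks**

Step 2 (acetaldehyde trapping of the hindered aryllithium). Acetaldehyde is volatile, oligomerises and can be enolised, so 4 may simply be recovered. The fallback sets out from 4: lithiate as before to aryllithium 6 and quench with DMF, which cannot be enolised, to give 2,3-dimethoxy-6-(methoxymethoxy)benzaldehyde F1. Methylmagnesium bromide in THF at 0 °C then adds to this aldehyde, and the route is rejoined at carbinol 7.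

Step 5 (Claisen–Schmidt condensation of a 2',6'-disubstituted acetophenone). The ketone is hindered and twisted out of conjugation, so condensation can be slow and Cannizzaro loss of 10 may compete. The fallback sets out from 9: form the phenoxide–enolate dianion with LiHMDS (4 equiv, THF, −78 °C) and C-acylate it with 3,4,5-trimethoxybenzoyl chloride. This intermolecular Claisen-type condensation gives 1-(6-hydroxy-2,3-dimethoxyphenyl)-3-(3,4,5-trimethoxyphenyl)propane-1,3-dione F2. Cyclodehydration with catalytic H2SO4 in acetic acid at 95 °C closes the pyranone ring and returns directly at target 15, so step 6 is not needed.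

Step 6 (iodine/DMSO oxidative cyclisation). Hot HI can remove the 5-O-methyl group peri to the carbonyl, or the reaction can stall at the flavanone. The fallback sets out from 12: ring-close with NaOAc in refluxing ethanol and isolate flavanone 13, then dehydrogenate it with DDQ in refluxing dioxane (hydride abstraction, no HI present), returning at target 15. This fallback makes no compound outside the list (F0).

**Further compounds**
F1 | step 2 | 2,3-dimethoxy-6-(methoxymethoxy)benzaldehyde | COCOc1ccc(OC)c(OC)c1C=O
F2 | step 5 | 1-(6-hydroxy-2,3-dimethoxyphenyl)-3-(3,4,5-trimethoxyphenyl)propane-1,3-dione | COc1cc(C(=O)CC(=O)c2c(O)ccc(OC)c2OC)cc(OC)c1OC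
F0 | step 6 | none | none
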